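- Reagent is what each turn of the chain takes up. None of it is dissolved at the start, so the gas, held at 4.4 mM, has to supply it first, while 0.95 mM of initiator starts the chains.

| setting | red | amber | theta | gamma |
|---|---|---|---|---|
| starting material | 0.013 M | 0.054 M | 0.019 M | 0.060 M |
| gas | 4.4 mM (held) | 4.4 mM (held) | 4.4 mM (held) | 4.4 mM (held) |
| initiator | 0.95 mM | 0.95 mM | 0.95 mM | 0.95 mM |
| remark | run made earlier | run made earlier |  |  |
| time |  |  | 10 h | 15 h |

- red (time / h: target / %, starting material / %): 1.33: 3.9, 95.8; 2.50: 12.1, 87.3; 4.00: 24.1, 76.6; 5.00: 31.2, 69.3; 6.00: 38.1, 61.4; 8.00: 53.6, 46.0
- amber (time / h: target / %, starting material / %): 0.500: 0.9, 100.0; 1.33: 1.1, 98.8; 2.50: 2.9, 96.8; 4.00: 5.2, 95.3; 5.00: 7.5, 92.8; 8.00: 13.1, 86.9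

(standard deviation of a reading: 0.5 percentage points)

- percentages count the starting material that a species holds: one ended chains A counts as two
- at the start none of reagent is dissolved
- what may be going on: reagent + first chain carrier -> target + second chain carrier; 2 second chain carrier -> ended chains B; starting material + initiating radical -> capped initiator + first chain carrier; 2 first chain carrier -> ended chains A; starting material + second chain carrier -> released group + first chain carrier; gas <-> reagent; initiator -> 2 initiating radical

1. which of the two ends with the higher amount of target, in percent of the starting material charged ("neither" if they lie within 2 percentage points) (theta / gamma / neither)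
2. target at the end, in percent of the starting material charged, theta
3. target at the end, in percent of the starting material charged, gamma

- First instants: target is slow to appear, with 3.9% in the red run and 1.1% in the amber run at 1.33 h. I read this as a lag while reagent builds up from nothing.
- Middle: I take reagent itself to be at steady state, made as fast as it is used, so target should form as fast as reagent arrives. From 4.00 h to 8.00 h the red run gains 0.959 mM h⁻¹ and the amber run 1.07 mM h⁻¹, although the amber run holds 4.15 times the starting material.
- So I read the rate as zero order in starting material over these readings. The mean of the two slopes is my supply rate, 1.01 mM h⁻¹: target formed per hour, as a concentration rather than a percentage.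
- Extrapolating the target of the two runs at 8.00 h back along this rate gives a lag of 1.07 h.
- End: my reckoning gives theta 9.05 mM of target, which is 47.6% of its charge, so its starting material lasts. Gamma gets 14.1 mM, which is more in concentration, but its charge is 3.16 times that of theta, so this is only 23.5%, and I choose theta.
- The forecast also chooses theta, with 47% and 23%, each a little under my figures, and it reasons: “So the rate is zero order in starting material.”
- The simulation gives theta, with 47.4% for theta and 23.4% for gamma.

    reagent + first chain carrier → target + second chain carrier (k = 35700 M⁻¹ s⁻¹)
    2 second chain carrier → ended chains B (k = 1.80 × 10⁷ M⁻¹ s⁻¹)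
    starting material + initiating radical → capped initiator + first chain carrier (k = 6.59 × 10⁵ M⁻¹ s⁻¹)
    2 first chain carrier → ended chains A (k = 9.00 × 10⁷ M⁻¹ s⁻¹)
    starting material + second chain carrier → released group + first chain carrier (k = 26800 M⁻¹ s⁻¹)
    gas ⇌ reagent, rate k6*(csat - [reagent]) (kL = 0.557 h⁻¹)
    initiator → 2 initiating radical (k = 0.00322 h⁻¹)

- At 15.0 h gamma holds 0.00260 M of reagent, made 1.00 times as fast as it is used, and gas uptake at that level is 1.00 mM h⁻¹, against the supply rate of 1.01 mM h⁻¹ read from the two earlier runs. The neighbouring flask is gamma read at 6.0 h. The same reckoning, the supply rate times the time after the lag, divided by the charge, gives it 8.33%. That flask holds 8.36% of target.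

The readings come from a simulation with made-up constants; noise was put on by code.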